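**Strategy.** The route rests on cutting each 3-substituted furan at the bond between ring positions 3 and 4. That is the bond between the ring carbon that carries the chain (ring A on C1, ring B on C11 of the C1–C11 chain) and the adjacent ring CH. One double ring-closing metathesis forms both of these bonds as ring alkenes and closes two 5-methoxy-2,5-dihydrofurans. Their acetal carbon already carries the leaving group needed for aromatisation. The precursor is the C6 silyl ether of the (3E,6R,8S) chain, made from (S)-citronellal, whose two ends are 2-methyleneallyl ethers of acrolein methyl acetal.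

Key step: step 8

Numbering: chain atoms run C1 (bearing ring A, alkene side) to C11 (bearing ring B); the target is (3E,6R,8S). TBS = tert-butyldimethylsilyl.

Assumption: the binaphthyl phosphoric acid is taken to show the same facial preference in allenylboration as in allylboration of aldehydes ((R)-acid, Re face), so the (S)-acid is specified for the Si-face addition that gives 6R; the configuration of 4 should be confirmed by Mosher ester analysis before it is carried on.

Step 1
Reactants: 1 (S)-citronellal; 2 allenylboronic acid pinacol ester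
Product: 4 (4R,6S)-6,10-dimethylundec-9-en-1-yn-4-ol, via pinacol borate ester 3 (not isolated)
Conditions: (S)-TRIP [(S)-3,3′-bis(2,4,6-triisopropylphenyl)-1,1′-binaphthyl-2,2′-diyl hydrogen phosphate] (10 mol%), 4 Å MS, toluene, −20 °C; aq. NaHCO3
Reagents that add atoms: allenylboronic acid pinacol ester (compound 2), C=C=CB1OC(C)(C)C(C)(C)O1
Why: Brønsted acid-catalysed allenylboration (SE2′ propargylation) through a closed six-membered chair transition state in which the phosphoric acid binds a boronate oxygen and the formyl hydrogen; the (S)-acid should direct addition to the Si face of the aldehyde and so set C6 as R under catalyst control, the remote C8 centre (S, from 1) being too far away to interfere.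

Step 2
Reactants: 4 (4R,6S)-6,10-dimethylundec-9-en-1-yn-4-ol
Product: 5 tert-butyl{[(4R,6S)-6,10-dimethylundec-9-en-1-yn-4-yl]oxy}dimethylsilane
Conditions: TBSCl, imidazole, DMF, rt
Reagents that add atoms: tert-butyldimethylsilyl chloride, CC(C)(C)[Si](C)(C)Cl
Why: Imidazole-promoted silylation of a secondary alcohol masks C6–OH as an ether that is stable to ozone, AlMe3, n-BuLi, Grignard reagents and mild acid, and it touches no stereocentre.

Step 3
Reactants: 5 tert-butyl{[(4R,6S)-6,10-dimethylundec-9-en-1-yn-4-yl]oxy}dimethylsilane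
Product: 7 (4S,6R)-6-[(tert-butyldimethylsilyl)oxy]-4-methylnon-8-yn-1-ol, via aldehyde 6 (not isolated)
Conditions: O3, CH2Cl2/MeOH, Sudan Red 7B (indicator), −78 °C; then NaBH4, −78 °C → rt
Reagents that add atoms: ozone, [O-][O+]=O
Why: Ozonolysis with reductive work-up; the electron-rich trisubstituted alkene reacts with ozone far faster than the terminal alkyne, and the dye marks the end point so that the alkyne is not over-oxidised.

Step 4
Reactants: 7 (4S,6R)-6-[(tert-butyldimethylsilyl)oxy]-4-methylnon-8-yn-1-ol; 8 oxirane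
Product: 11 (3E,6R,8S)-6-[(tert-butyldimethylsilyl)oxy]-4,8-dimethylundec-3-ene-1,11-diol, via alkenylalane 9 (not isolated), via lithium alanate 10 (not isolated)
Conditions: AlMe3 (4 equiv), (C5H5)2ZrCl2 (0.3 equiv), CH2Cl2, 0 °C → rt; volatiles removed; hexane/THF, n-BuLi (2 equiv), −78 → 0 °C; oxirane (THF solution), 0 °C → rt; aq. potassium sodium tartrate
Reagents that add atoms: trimethylaluminium, C[Al](C)C; oxirane (compound 8), C1CO1
Why: Negishi zirconium-catalysed methylalumination adds CH3 and Al syn across the terminal alkyne with aluminium at the terminal carbon (the free hydroxyl is carried as its dimethylaluminium alkoxide), and the lithium alanate opens oxirane with retention of the alkenyl geometry, which sets the 3E alkene.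

Step 5
Reactants: 11 (3E,6R,8S)-6-[(tert-butyldimethylsilyl)oxy]-4,8-dimethylundec-3-ene-1,11-diol
Product: 12 {[(3E,6R,8S)-1,11-dibromo-4,8-dimethylundec-3-en-6-yl]oxy}(tert-butyl)dimethylsilane
Conditions: CBr4, PPh3, 2,6-lutidine, CH2Cl2, 0 °C
Reagents that add atoms: carbon tetrabromide, BrC(Br)(Br)Br
Why: Appel bromination converts both primary alcohols into bromides by SN2 displacement of the alkoxyphosphonium ions, while the lutidine buffer keeps the secondary silyl ether and the alkene intact.

Step 6
Reactants: 12 {[(3E,6R,8S)-1,11-dibromo-4,8-dimethylundec-3-en-6-yl]oxy}(tert-butyl)dimethylsilane; 13 propargyl alcohol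
Product: 16 (5E,8R,10S)-8-[(tert-butyldimethylsilyl)oxy]-6,10-dimethyl-2,14-dimethylidenepentadec-5-ene-1,15-diol, via bis-Grignard reagent 14 (not isolated), via cyclic alkenylmagnesium adduct 15 (not isolated)
Conditions: Mg turnings, THF, 40 °C; then added to ClMgOCH2C≡CH (from 13 and MeMgCl, THF, 0 °C) and CuI (20 mol%), THF/Et2O, 0 → 35 °C; aq. NH4Cl
Reagents that add atoms: propargyl alcohol (compound 13), C#CCO
Why: Copper-catalysed carbomagnesiation of a propargylic alkoxide: each alkylmagnesium terminus adds to the internal alkyne carbon with magnesium chelated between oxygen and the terminal carbon, and protonation on work-up gives the 2-alkylallyl alcohol at both ends; premetalation of 13 with MeMgCl means that none of the bis-Grignard reagent is spent on the hydroxyl group.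

Step 7
Reactants: 16 (5E,8R,10S)-8-[(tert-butyldimethylsilyl)oxy]-6,10-dimethyl-2,14-dimethylidenepentadec-5-ene-1,15-diol; 17 methoxyallene
Product: 18 tert-butyl{[(5E,8R,10S)-1,15-bis[(1-methoxyprop-2-en-1-yl)oxy]-6,10-dimethyl-2,14-dimethylidenepentadec-5-en-8-yl]oxy}dimethylsilane (acetal epimers)
Conditions: methoxyallene (6 equiv), Pd(OAc)2 (5 mol%), dppp (7.5 mol%), Et3N, MeCN, rt → 50 °C
Reagents that add atoms: methoxyallene (compound 17), COC=C=C
Why: Palladium-catalysed hydroalkoxylation of an alkoxyallene: a 1-methoxy-π-allylpalladium intermediate, formed from zerovalent palladium and the allene, is attacked by each primary allylic alcohol at the oxygen-bearing terminus to give the mixed acrolein acetal under basic conditions that leave the silyl ether untouched, and the configuration at the new acetal carbons is of no consequence.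

Step 8
Reactants: 18 tert-butyl{[(5E,8R,10S)-1,15-bis[(1-methoxyprop-2-en-1-yl)oxy]-6,10-dimethyl-2,14-dimethylidenepentadec-5-en-8-yl]oxy}dimethylsilane (acetal epimers)
Product: 19 tert-butyl{[(3E,6R,8S)-1,11-bis(5-methoxy-2,5-dihydrofuran-3-yl)-4,8-dimethylundec-3-en-6-yl]oxy}dimethylsilane (acetal epimers)
Conditions: second-generation Grubbs catalyst RuCl2(=CHPh)(PCy3)(H2IMes) (10 mol%), degassed CH2Cl2 (0.005 M), 40 °C
Reagents that add atoms: none
Why: The ruthenium benzylidene exchanges onto the monosubstituted vinyl group of each acrolein acetal, the alkylidene so formed adds to the tethered 1,1-disubstituted alkene in a [2+2] cycloaddition, and cycloreversion of the ruthenacyclobutane releases the ring alkene while the methylidene carrier leaves as ethene. The closest known reaction type is ring-closing olefin metathesis of allyl 1-alkoxyallyl ethers to 2-alkoxy-2,5-dihydrofurans, used as a furan synthesis. Ring A (on C1) and ring B (on C11) each close as a five-membered ring at carbon–carbon, between the chain-bearing ring carbon and the adjacent CH, the C–O bonds being already in place. No stereocentre is created, the acetal carbons remain an epimer mixture that is erased on aromatisation, and C6, C8 and the 3E alkene are not touched. The step needs chemoselectivity for twofold five-ring closure over cross-metathesis between the termini, end-to-end macrocyclisation and attack on the C3=C4 alkene. High dilution, the kinetic preference for five-membered closure and the hindrance of the trisubstituted C3=C4 alkene, which could only close an eight-membered ring, secure it.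

Step 9
Reactants: 19 tert-butyl{[(3E,6R,8S)-1,11-bis(5-methoxy-2,5-dihydrofuran-3-yl)-4,8-dimethylundec-3-en-6-yl]oxy}dimethylsilane (acetal epimers)
Product: 20 tert-butyl{[(3E,6R,8S)-1,11-di(furan-3-yl)-4,8-dimethylundec-3-en-6-yl]oxy}dimethylsilane
Conditions: PPTS (20 mol%), CH2Cl2, rt
Reagents that add atoms: none
Why: Acid-catalysed elimination of methanol: ionisation of each allylic acetal to the cyclic oxocarbenium ion and loss of a proton from the ring CH2 gives the aromatic furan, and catalytic pyridinium tosylate is too weak to cleave the secondary silyl ether or to protonate the C3=C4 alkene.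

Step 10
Reactants: 20 tert-butyl{[(3E,6R,8S)-1,11-di(furan-3-yl)-4,8-dimethylundec-3-en-6-yl]oxy}dimethylsilane
Product: 21 (3E,6R,8S)-1,11-di(furan-3-yl)-4,8-dimethylundec-3-en-6-ol
Conditions: Bu4NF, THF, 0 °C → rt
Reagents that add atoms: none
Why: Fluoride-mediated desilylation driven by the strength of the Si–F bond; the furans, the trisubstituted alkene and both stereocentres are inert to Bu4NF.

Step 11
Reactants: 21 (3E,6R,8S)-1,11-di(furan-3-yl)-4,8-dimethylundec-3-en-6-ol
Product: 22 (3E,6R,8S)-1,11-di(furan-3-yl)-4,8-dimethylundec-3-en-6-yl acetate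
Conditions: Ac2O, pyridine, DMAP (cat.), CH2Cl2, rt
Reagents that add atoms: acetic anhydride, CC(=O)OC(C)=O
Why: DMAP-catalysed O-acetylation of the secondary alcohol takes place at oxygen with retention of the 6R configuration and does not affect the furans under these base-buffered conditions.

**Compound list**

1 | (S)-citronellal, (3S)-3,7-dimethyloct-6-enal | O=CC[C@@H](C)CCC=C(C)C | starting material
2 | allenylboronic acid pinacol ester, 4,4,5,5-tetramethyl-2-(propa-1,2-dien-1-yl)-1,3,2-dioxaborolane | C=C=CB1OC(C)(C)C(C)(C)O1 | starting material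
3 | pinacol borate ester of 4, 2-{[(4R,6S)-6,10-dimethylundec-9-en-1-yn-4-yl]oxy}-4,4,5,5-tetramethyl-1,3,2-dioxaborolane | C#CC[C@H](OB1OC(C)(C)C(C)(C)O1)C[C@@H](C)CCC=C(C)C | intermediate
4 | (4R,6S)-6,10-dimethylundec-9-en-1-yn-4-ol | C#CC[C@H](O)C[C@@H](C)CCC=C(C)C | intermediate
5 | tert-butyl{[(4R,6S)-6,10-dimethylundec-9-en-1-yn-4-yl]oxy}dimethylsilane | C#CC[C@H](O[Si](C)(C)C(C)(C)C)C[C@@H](C)CCC=C(C)C | intermediate
6 | (4S,6R)-6-[(tert-butyldimethylsilyl)oxy]-4-methylnon-8-ynal | C#CC[C@H](O[Si](C)(C)C(C)(C)C)C[C@@H](C)CCC=O | intermediate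
7 | (4S,6R)-6-[(tert-butyldimethylsilyl)oxy]-4-methylnon-8-yn-1-ol | C#CC[C@H](O[Si](C)(C)C(C)(C)C)C[C@@H](C)CCCO | intermediate
8 | oxirane | C1CO1 | starting material
9 | (E)-alkenyldimethylalane from 7, hydroxyl carried as dimethylaluminium alkoxide | C[Al](C)/C=C(\C)C[C@H](O[Si](C)(C)C(C)(C)C)C[C@@H](C)CCCO[Al](C)C | intermediate
10 | lithium (E)-alkenyl(butyl)dimethylalanate from 9 | [Li+].CCCC[Al-](C)(C)/C=C(\C)C[C@H](O[Si](C)(C)C(C)(C)C)C[C@@H](C)CCCO[Al](C)C | intermediate
11 | (3E,6R,8S)-6-[(tert-butyldimethylsilyl)oxy]-4,8-dimethylundec-3-ene-1,11-diol | CC(C)(C)[Si](C)(C)O[C@@H](C/C(C)=C/CCO)C[C@@H](C)CCCO | intermediate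
12 | {[(3E,6R,8S)-1,11-dibromo-4,8-dimethylundec-3-en-6-yl]oxy}(tert-butyl)dimethylsilane | CC(C)(C)[Si](C)(C)O[C@@H](C/C(C)=C/CCBr)C[C@@H](C)CCCBr | intermediate
13 | propargyl alcohol, prop-2-yn-1-ol | C#CCO | starting material
14 | bis-Grignard reagent from 12, C1 and C11 as CH2MgBr | CC(C)(C)[Si](C)(C)O[C@@H](C/C(C)=C/CC[Mg]Br)C[C@@H](C)CCC[Mg]Br | intermediate
15 | twofold cyclic alkenylmagnesium alkoxide adduct (two 1-oxa-2-magnesacyclopent-3-ene rings) | CC(C)(C)[Si](C)(C)O[C@@H](C/C(C)=C/CCC1=C[Mg]OC1)C[C@@H](C)CCCC1=C[Mg]OC1 | intermediate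
16 | (5E,8R,10S)-8-[(tert-butyldimethylsilyl)oxy]-6,10-dimethyl-2,14-dimethylidenepentadec-5-ene-1,15-diol | CC(C)(C)[Si](C)(C)O[C@@H](C/C(C)=C/CCC(=C)CO)C[C@@H](C)CCCC(=C)CO | intermediate
17 | methoxyallene, 1-methoxypropa-1,2-diene | COC=C=C | starting material
18 | tert-butyl{[(5E,8R,10S)-1,15-bis[(1-methoxyprop-2-en-1-yl)oxy]-6,10-dimethyl-2,14-dimethylidenepentadec-5-en-8-yl]oxy}dimethylsilane (acetal epimers) | CC(C)(C)[Si](C)(C)O[C@@H](C/C(C)=C/CCC(=C)COC(OC)C=C)C[C@@H](C)CCCC(=C)COC(OC)C=C | intermediate
19 | tert-butyl{[(3E,6R,8S)-1,11-bis(5-methoxy-2,5-dihydrofuran-3-yl)-4,8-dimethylundec-3-en-6-yl]oxy}dimethylsilane (acetal epimers) | CC(C)(C)[Si](C)(C)O[C@@H](C/C(C)=C/CCC1=CC(OC)OC1)C[C@@H](C)CCCC1=CC(OC)OC1 | intermediate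
20 | tert-butyl{[(3E,6R,8S)-1,11-di(furan-3-yl)-4,8-dimethylundec-3-en-6-yl]oxy}dimethylsilane | CC(C)(C)[Si](C)(C)O[C@@H](C/C(C)=C/CCc1ccoc1)C[C@@H](C)CCCc1ccoc1 | intermediate
21 | (3E,6R,8S)-1,11-di(furan-3-yl)-4,8-dimethylundec-3-en-6-ol | O[C@@H](C/C(C)=C/CCc1ccoc1)C[C@@H](C)CCCc1ccoc1 | intermediate
22 | (3E,6R,8S)-1,11-di(furan-3-yl)-4,8-dimethylundec-3-en-6-yl acetate | CC(=O)O[C@@H](C/C(C)=C/CCc1ccoc1)C[C@@H](C)CCCc1ccoc1 | target

**Total step count:** 11
**Longest linear sequence:** 11 steps (1 → 22)

**Steps most likely to fail**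

1. Step 6 (twofold carbomagnesiation). The acetylenic C–H of the magnesium alkoxide may protonate the bis-Grignard reagent faster than the copper-mediated addition, and the second terminus may fail to add once the first has. Chain ends reduced to CH3 and mono-adducts would then build up. The fallback sets out from dibromide 12 and returns at diol 16. 2-Bromoprop-2-en-1-ol would be protected with 3,4-dihydro-2H-pyran (PPTS, CH2Cl2) as 2-[(2-bromoprop-2-en-1-yl)oxy]oxane F1. Zinc insertion into 12 (Zn dust, LiCl, THF, 50 °C) should give the bis(alkylzinc bromide) F2. Twofold Negishi coupling of it with F1 (Pd(OAc)2, SPhos, THF, rt) should give the bis(oxan-2-yl) ether of 16 F3. PPTS in MeOH at rt should then release 16 without loss of the secondary silyl ether.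

2. Step 4 (methylalumination and oxirane opening). The aluminium alkoxide at the hydroxyl terminus may compete for n-BuLi and hold the alanate in unreactive aggregates. Oxirane would then be opened slowly, and protodealumination on work-up would return the methylated terminal alkene. The fallback sets out from alkynol 7 and returns at diol 11. The same methylalumination via 9 would be quenched with I2 (THF, −30 °C) to give (4S,6R,8E)-6-[(tert-butyldimethylsilyl)oxy]-9-iodo-4,8-dimethylnon-8-en-1-ol F4. Suzuki–Miyaura coupling with CH2=CHBF3K (PdCl2(dppf), Et3N, n-PrOH, 80 °C) should give (4S,6R,8E)-6-[(tert-butyldimethylsilyl)oxy]-4,8-dimethylundeca-8,10-dien-1-ol F5. 9-BBN (THF, 0 °C → rt; then NaOH, H2O2) should hydroborate only the terminal vinyl group, anti-Markovnikov, and give 11.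

3. Step 1 (propargylation). Facial discrimination at an unbranched aliphatic aldehyde may be insufficient, or its sense may be opposite to the one assumed, so that C6 epimers form that are hard to separate. The fallback sets out from 1 and returns at 4. Corey–Chaykovsky methylenation (Me3S+ I−, KHMDS, THF, 0 °C) would convert 1 into 2-[(2S)-2,6-dimethylhept-5-en-1-yl]oxirane (epimers at the oxirane carbon) F6. Hydrolytic kinetic resolution would use the enantiomer of N,N′-bis(3,5-di-tert-butylsalicylidene)-1,2-cyclohexanediaminocobalt acetate (trivalent cobalt) that consumes the (2S)-epoxide, expected to be the (R,R)-complex, with 0.55 equiv H2O. It should leave (2R)-2-[(2S)-2,6-dimethylhept-5-en-1-yl]oxirane F7, at most half of the material. Opening at the CH2 terminus with LiC≡CH·H2NCH2CH2NH2 in DMSO should give 4, with C6 fixed by the resolution and not by an addition.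

**Further compounds**

F1 | step 6 | 2-[(2-bromoprop-2-en-1-yl)oxy]oxane | C=C(Br)COC1CCCCO1
F2 | step 6 | bis(alkylzinc bromide) from 12, C1 and C11 as CH2ZnBr | CC(C)(C)[Si](C)(C)O[C@@H](C/C(C)=C/CC[Zn]Br)C[C@@H](C)CCC[Zn]Br
F3 | step 6 | bis(oxan-2-yl) ether of 16 | CC(C)(C)[Si](C)(C)O[C@@H](C/C(C)=C/CCC(=C)COC1CCCCO1)C[C@@H](C)CCCC(=C)COC1CCCCO1
F4 | step 4 | (4S,6R,8E)-6-[(tert-butyldimethylsilyl)oxy]-9-iodo-4,8-dimethylnon-8-en-1-ol | I/C=C(\C)C[C@H](O[Si](C)(C)C(C)(C)C)C[C@@H](C)CCCO
F5 | step 4 | (4S,6R,8E)-6-[(tert-butyldimethylsilyl)oxy]-4,8-dimethylundeca-8,10-dien-1-ol | C=C/C=C(\C)C[C@H](O[Si](C)(C)C(C)(C)C)C[C@@H](C)CCCO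
F6 | step 1 | 2-[(2S)-2,6-dimethylhept-5-en-1-yl]oxirane (epimers at the oxirane carbon) | C1OC1C[C@@H](C)CCC=C(C)C
F7 | step 1 | (2R)-2-[(2S)-2,6-dimethylhept-5-en-1-yl]oxirane | C1O[C@@H]1C[C@@H](C)CCC=C(C)C
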